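The trap in east was its charge of coupling partner, which looked close to the midnight run, although substrate takes partner away as it reacts.

| flask | substrate | coupling partner | remark | time |
|---|---|---|---|---|
| midnight | 0.010 M | 0.017 M | run made earlier |  |
| dawn | 0.010 M | 0.053 M | run made earlier |  |
| west | 0.010 M | 0.0400 M |  | 15 d |
| east | 0.010 M | 0.0120 M |  | 8.0 d |

| run | time / d | target / % | substrate / % |
|---|---|---|---|
| midnight | 0.500 | 15 | 63 |
| midnight | 1.25 | 24 | 38 |
| midnight | 2.50 | 38 | 18 |
| midnight | 4.00 | 43 | 3 |
| midnight | 6.00 | 42 | 0 |
| dawn | 0.417 | 36 | 35 |
| dawn | 0.833 | 53 | 14 |
| dawn | 1.67 | 58 | 1 |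
| dawn | 3.00 | 61 | 1 |
| dawn | 6.00 | 59 | 2 |

(each reading ± 2 percentage points)

1. the flask that ends with the higher amount of target, in percent of the substrate charged, or "neither" when 2 percentage points or less lies between them (west / east / neither)
2. final target, as a percentage of the substrate charged, in west
3. final target, as a percentage of the substrate charged, in east

- the numbers in the tables scatter by 2 percentage points (one standard deviation)
- a reading or a percentage of target counts all its forms, free or not

I assumed each substrate took one partner, so I worked with the spare partner: the charge less the substrate charge, the excess over the limiting reagent. By charge, midnight stood 1.42 times above east; by spare partner, 7.00 mM against 2.00 mM, it stood 3.50 times above. Dawn had 43.0 mM spare and west 30.0 mM.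

At each last reading I took the loss ratio, the charge not found as target over the charge found as target: 1.38 in midnight, 0.695 in dawn. Between those runs the ratio fell 0.378 powers of ten per power of ten of spare partner, my loss slope. That gave me 55.7 % target in west. In east, which lay below both runs, the ratio came to 2.22, so target 31.1 %.

The forecast chose west, with 56 % (51 % to 60 %) in west and 35 % (29 % to 40 %) in east, higher than my east. Its ground: “Incomplete conversion and partner depletion trim east to about 35%.”

The flasks gave 54.3 % in west and 28.0 % in east, so west ended higher.

    substrate + coupling partner ⇌ target (K = 470 M⁻¹, k = 4.60 × 10⁻⁴ M⁻¹ s⁻¹)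
    substrate + target → side product (k = 0.00420 M⁻¹ s⁻¹)
    target ⇌ isomer of the product (K = 3.00, k = 2.50 × 10⁻⁶ s⁻¹)
    crystals ⇌ target, rate k4*(cs4 - [target]) while solid is left; crystals form when [target] > cs4 (solubility = 0.330 mM, k = 7.10 × 10⁻⁵ s⁻¹)

East's loss ratio came to 2.57, above my 2.22. For a neighbour, east with 0.030 M of coupling partner, the loss slope gives 51.9 % target, and that flask held 52.2 %. In east at 1.07 d, dissolved target had a half-life of 0.36 d in the step with substrate into side product, shorter than the 2.0 d substrate had in the forward step to target. In east at that time, with each step taken net and passage into its other forms counted as use, dissolved target was made at 0.940 times the rate it was used.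

All runs were computed for an exercise; the scatter is artificial.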